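**Assumptions (one line):** The C6 OMe anomer and the exo C16 methyl of the target are the thermodynamic ones, the endo Diels–Alder diastereomer is separated by chromatography, and (R)-BINAP gives the (R)-3-alkenylcyclohexanone by analogy with arylboronic acid additions.

## Retrosynthetic overview
1. Target (21) comes from methanolysis of a lactol. The C15 ketone and C16 methyl come from Riley oxidation, oxidation and hydrogenation of an exocyclic alkene on the bicyclo[3.2.1]octane.
2. The bicyclo[3.2.1]octane (ring D, quaternary C8) is closed last. A Pd(II)-mediated oxidative cycloalkenylation joins the silyl ketene acetal of the spiro-δ-lactone to the C13 isopropenyl group.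
3. The C9–C10 bond and the spirolactone come from a Ti(III) epoxide-opening radical 7-endo cyclization through a C6 acylal tether, followed by translactonization.
4. Fragments: ring-C acid (Rh asymmetric conjugate addition) and ring-A lactol (Diels–Alder of 4-methylbutenolide, enzymatically resolved).
5. Ring-formation order: ring A with the THF ring (Diels–Alder), ring C (preformed), the 6,7-lactone then the spiro-δ-lactone (radical step), the methyl acetal, then ring D.

## Route

**Step 1**
Reactants: 1 cyclohex-2-en-1-one; 2 isopropenylboronic acid pinacol ester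
Product: 3 (R)-3-(prop-1-en-2-yl)cyclohexan-1-one
Conditions: [Rh(cod)Cl]2, (R)-BINAP, aq. KOH, dioxane/H2O, 50 °C
Reagents that add atoms: none
Why: Hayashi–Miyaura Rh-catalysed asymmetric 1,4-addition; the chiral Rh–BINAP enolate sets C13, which becomes the bridgehead.

**Step 2**
Reactants: 3
Product: 4 (R)-5-(prop-1-en-2-yl)cyclohex-1-en-1-yl triflate
Conditions: LDA, THF, −78 °C; then PhNTf2, −78 → 0 °C
Reagents that add atoms: PhNTf2, FC(F)(F)S(=O)(=O)N(c1ccccc1)S(=O)(=O)C(F)(F)F
Why: kinetic enolization at the less hindered α-carbon (C9 side, remote from C13) followed by O-triflation; the minor regioisomer is removed by chromatography and the C13 stereocentre is untouched.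

**Step 3**
Reactants: 4
Product: 5 (R)-5-(prop-1-en-2-yl)cyclohex-1-ene-1-carboxylic acid
Conditions: Pd(OAc)2, PPh3, LiCl, CO (1 atm), n-Bu3N, DMF/H2O, 60 °C
Reagents that add atoms: carbon monoxide, [C-]#[O+]; water, O
Why: Pd-catalysed hydroxycarbonylation of the vinyl triflate (Cacchi-type) installs C7 as the carboxylic acid and leaves the isopropenyl group and the C13 stereocentre untouched.

**Step 4**
Reactants: 6 4-methylfuran-2(5H)-one; 7 (E)-1-(trimethylsiloxy)buta-1,3-diene
Product: 8 rac-(3aR*,7S*,7aR*)-7-hydroxy-3a-methyl-3a,4,7,7a-tetrahydro-2-benzofuran-1(3H)-one (endo, cis-fused lactone)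
Conditions: toluene, BHT, 160 °C, sealed tube; then 1 M HCl, THF
Reagents that add atoms: none
Why: normal-demand Diels–Alder; the butenolide β-carbon bonds to the diene CH2 terminus (ortho rule), placing the C10–O carbon next to C5. Suprafacial addition fixes C4/C5 cis-fused (C19 and C6 cis, Me and H cis), and HCl cleaves the allylic TMS ether. The product is racemic.

**Step 5**
Reactants: 8
Product: 9 rac-7-hydroxy-3a-methylhexahydro-2-benzofuran-1(3H)-one
Conditions: H2 (1 atm), 10% Pd/C, EtOAc, rt; chromatographic removal of the minor exo diastereomer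
Reagents that add atoms: none
Why: hydrogenation of the disubstituted C1=C2 alkene; no stereocentre is changed. The exo-alcohol diastereomer is removed here so that the resolution in step 6 deals with a single racemate.

**Step 6**
Reactants: 9
Product: 10 (3aR,7S,7aR)-7-hydroxy-3a-methylhexahydro-2-benzofuran-1(3H)-one
Conditions: lipase PS-C, vinyl acetate, t-BuOMe, 30 °C, stopped at ~50% conversion; unreacted alcohol isolated
Reagents that add atoms: none in the desired product (vinyl acetate, C=COC(C)=O, acetylates the discarded enantiomer)
Why: enzymatic kinetic resolution of the secondary alcohol fixes the absolute configuration of C4 and C5, the only ring-A stereocentres that survive the next oxidation.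

**Step 7**
Reactants: 10
Product: 11 (3aR,7aR)-3a-methylhexahydro-2-benzofuran-1,7-dione
Conditions: Dess–Martin periodinane, NaHCO3, CH2Cl2, rt
Reagents that add atoms: none
Why: alcohol oxidation. The cis-fused lactone is the stable ring fusion and the quaternary C4 cannot epimerize, so the enantiomeric purity is kept; mild buffered conditions avoid epimerization at C5.

**Step 8**
Reactants: 11
Product: 12 (3aR,7aS)-3a-methyl-7-methylenehexahydro-2-benzofuran-1(3H)-one
Conditions: Zn, CH2Br2, TiCl4, THF/CH2Cl2, 0 °C → rt
Reagents that add atoms: dibromomethane, BrCBr (supplies the =CH2, i.e. C20)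
Why: Takai–Lombardo methylenation tolerates the enolizable β-keto-lactone and does not touch the lactone carbonyl.

**Step 9**
Reactants: 12
Product: 13 spiro-epoxide at C10 (epoxide epimers not defined)
Conditions: mCPBA, NaHCO3, CH2Cl2, 0 °C
Reagents that add atoms: mCPBA, OOC(=O)c1cccc(Cl)c1
Why: Prilezhaev epoxidation of the only alkene. The epoxide configuration is irrelevant because it is opened to a planar tertiary radical.

**Step 10**
Reactants: 13
Product: 14 lactol (C6 anomers)
Conditions: DIBAL-H (1.1 equiv), CH2Cl2, −78 °C
Reagents that add atoms: none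
Why: partial reduction of the γ-lactone to the lactol, which sets the C6 oxidation level. The epoxide survives at −78 °C with a stoichiometric amount of hydride.

**Step 11**
Reactants: 14 lactol; 5 ring-C acid
Product: 15 acylal (lactol ester of 5; anomeric mixture)
Conditions: EDC·HCl, DMAP, CH2Cl2, 0 °C → rt
Reagents that add atoms: none
Why: Steglich esterification builds the O-tether between C6 and the enoate C7 carbonyl.

**Step 12**
Reactants: 15
Product: 16 spiro-δ-lactone lactol (C8-H and C6 epimeric)
Conditions: Cp2TiCl2 (2.5 equiv), Zn, THF, rt; then 1 M HCl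
Reagents that add atoms: none
Why: Nugent–RajanBabu Ti(III) opening of the epoxide gives the tertiary C10 radical with C20–OTi retained. The radical adds 7-endo (Giese) to C9 of the tethered enoate, on the equatorial face trans to C5–C6, because the axial C19 blocks the other face; this sets C10 and C9. A second Ti(III) reduces the α-ester radical to the enolate. The C20 alkoxide then transacylates onto C7 to give the six-membered spiro-lactone and release the lactol. C8 is left epimerizable and is reset in step 14.

**Step 13**
Reactants: 16
Product: 17 methyl acetal (C6-OMe on the convex face)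
Conditions: MeOH, PPTS, rt
Reagents that add atoms: methanol, CO
Why: acid-catalysed acetalization under thermodynamic control gives the convex-face (anomeric) OMe, cis to H5 and the C4 methyl, which sets C6.

**Step 14**
Reactants: 17
Product: 18 bicyclo[3.2.1]octane with exocyclic C16=C17 alkene
Conditions: (i) LiHMDS, TMSCl, THF, −78 °C; (ii) Pd(OAc)2 (cat.), DMSO, O2, MeCN, 60 °C
Reagents that add atoms: none (the TMS group is lost)
Why: Pd(II)-mediated oxidative cycloalkenylation (Toyota–Ihara type). The silyl ketene acetal bonds C8 to C15 on the same face as the C13 isopropenyl group, and β-H elimination toward C17 gives the exocyclic alkene. The quaternary C8 stereocentre is set by this intramolecular delivery, which also erases the C8 epimer issue from step 12.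

**Step 15**
Reactants: 18
Product: 19 C15 allylic alcohol
Conditions: SeO2, TBHP, CH2Cl2, rt
Reagents that add atoms: selenium dioxide, O=[Se]=O; tert-butyl hydroperoxide, CC(C)(C)OO
Why: Riley allylic oxidation at C15, the CH2 adjacent to the exocyclic alkene (the other allylic position is a bridgehead). The new carbinol stereocentre is destroyed in the next step.

**Step 16**
Reactants: 19
Product: 20 C15 enone
Conditions: Dess–Martin periodinane, NaHCO3, CH2Cl2, rt
Reagents that add atoms: none
Why: oxidation of the allylic alcohol to the α-methylene ketone.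

**Step 17**
Reactants: 20
Product: 21 ludongnin H
Conditions: H2 (1 atm), Pd/C, EtOAc, rt; filter, then DBU, toluene, 60 °C
Reagents that add atoms: none
Why: Pd/C reduces the enone C=C chemoselectively, leaving the ketone, acetal and lactone. DBU then equilibrates C16, α to the ketone, to the more stable exo-methyl epimer; C8 is quaternary and cannot epimerize.

## Compound list
1 | cyclohex-2-en-1-one | O=C1C=CCCC1 | starting material
2 | isopropenylboronic acid pinacol ester | CC(=C)B1OC(C)(C)C(C)(C)O1 | starting material
3 | (R)-3-(prop-1-en-2-yl)cyclohexan-1-one | O=C1CCC[C@@H](C(C)=C)C1 | intermediate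
4 | (R)-5-(prop-1-en-2-yl)cyclohex-1-en-1-yl triflate | FC(F)(F)S(=O)(=O)OC1=CCC[C@@H](C(C)=C)C1 | intermediate
5 | (R)-5-(prop-1-en-2-yl)cyclohex-1-ene-1-carboxylic acid | OC(=O)C1=CCC[C@@H](C(C)=C)C1 | intermediate
6 | 4-methylfuran-2(5H)-one | CC1=CC(=O)OC1 | starting material
7 | (E)-1-(trimethylsiloxy)buta-1,3-diene | C=C/C=C/O[Si](C)(C)C | starting material
8 | rac-(3aR*,7S*,7aR*)-7-hydroxy-3a-methyl-3a,4,7,7a-tetrahydro-2-benzofuran-1(3H)-one | O=C1OC[C@]2(C)CC=C[C@H](O)[C@H]12 | intermediate (racemic, drawn as one enantiomer)
9 | rac-7-hydroxy-3a-methylhexahydro-2-benzofuran-1(3H)-one | O=C1OC[C@]2(C)CCC[C@H](O)[C@H]12 | intermediate (racemic, drawn as one enantiomer)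
10 | (3aR,7S,7aR)-7-hydroxy-3a-methylhexahydro-2-benzofuran-1(3H)-one | O=C1OC[C@]2(C)CCC[C@H](O)[C@H]12 | intermediate
11 | (3aR,7aR)-3a-methylhexahydro-2-benzofuran-1,7-dione | O=C1OC[C@]2(C)CCCC(=O)[C@H]12 | intermediate
12 | (3aR,7aS)-3a-methyl-7-methylenehexahydro-2-benzofuran-1(3H)-one | O=C1OC[C@]2(C)CCCC(=C)[C@H]12 | intermediate
13 | spiro[oxirane-2,7'-benzofuranone] epoxide of 12 (epoxide epimers undefined) | O=C1OC[C@]2(C)CCCC3(CO3)[C@H]12 | intermediate
14 | lactol from DIBAL reduction of 13 (C6 anomers) | OC1OC[C@]2(C)CCCC3(CO3)[C@H]12 | intermediate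
15 | acylal of lactol 14 with acid 5 | O=C(C1=CCC[C@@H](C(C)=C)C1)OC1OC[C@]2(C)CCCC3(CO3)[C@H]12 | intermediate
16 | spiro-δ-lactone lactol with C13 isopropenyl (C8-H and C6 undefined) | OC1OC[C@]2(C)CCC[C@]3(COC(=O)C4C[C@H](C(C)=C)CC[C@H]43)[C@H]12 | intermediate
17 | C6 methyl acetal of 16 (C8-H undefined) | CO[C@H]1OC[C@]2(C)CCC[C@]3(COC(=O)C4C[C@H](C(C)=C)CC[C@H]43)[C@H]12 | intermediate
18 | 16,17-ene bicyclo[3.2.1]octane (15-deoxo) | CO[C@H]1OC[C@]2(C)CCC[C@]3(COC(=O)[C@@]45C[C@@H](CC[C@H]43)C(=C)C5)[C@H]12 | intermediate
19 | 15-hydroxy-16-ene (C15 epimer undefined) | CO[C@H]1OC[C@]2(C)CCC[C@]3(COC(=O)[C@@]45C[C@@H](CC[C@H]43)C(=C)C5O)[C@H]12 | intermediate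
20 | 15-oxo-16-ene (enone) | CO[C@H]1OC[C@]2(C)CCC[C@]3(COC(=O)[C@@]45C[C@@H](CC[C@H]43)C(=C)C5=O)[C@H]12 | intermediate
21 | ludongnin H | CO[C@H]1OC[C@]2(C)CCC[C@]3(COC(=O)[C@@]45C[C@@H](CC[C@H]43)[C@H](C)C5=O)[C@H]12 | target

**Total steps:** 17. **Longest linear sequence:** 14 steps, from the Diels–Alder (step 4) to the target (step 17).

## Three steps most likely to fail
1. **Step 12, Ti(III) 7-endo radical cyclization.** The enoate is trisubstituted, the ester must adopt the strained E conformation, the acylal is Lewis-acid labile, and the C9/C13 diastereoselectivity is uncertain. Fallback: use a 2-substituted acrylate tether so the radical adds to an unhindered CH2 terminus (C9), then build ring C afterwards by α,β-desaturation and an SmI2 ketyl–olefin/aldol cascade.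
2. **Step 14, Pd cycloalkenylation.** The ring closure forms a quaternary bridgehead by C8–C15 bond formation. Fallback: convert the isopropenyl group into a CH(CH3)C(O)N(OMe)Me side chain (hydroboration, oxidation, Weinreb amide) and close C8–C15 by intramolecular Claisen-type acylation of the lactone enolate, which gives the C15 ketone directly.
3. **Step 4, Diels–Alder of the β,β-disubstituted butenolide.** The dienophile is poorly reactive and the yield and regioselectivity may be low. Fallback: make the ring-A fragment by Cu-catalysed asymmetric conjugate addition of MeMgBr to 3-(MOMOCH2)cyclohex-2-enone with a formaldehyde enolate trap, then close the THF lactol, which avoids both the Diels–Alder and the resolution.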